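## Retrosynthetic overview

1. Gnetofuran A ⇒ Heck disconnection of the stilbene: a 5-bromo-dihydrobenzofuran core (rings B and C) plus 3,5-bis(silyloxy)styrene (ring A, from resorcinol by C–H borylation and vinylation).
2. Core ⇒ LiAlH4 reduction of a methyl trans-2-aryl-2,3-dihydrobenzofuran-3-carboxylate.
3. That ester ⇒ oxidative ring contraction (1,2-aryl shift, PhI(OAc)2) of a (2R)-flavanone. The six-membered pyranone ring is built first and then contracted to the five-membered dihydrofuran; C2 controls C3 (trans).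
4. (2R)-Flavanone ⇒ new catalytic enantioselective para-C–H conjugate addition of guaiacol to 6-bromo-8-methoxychromone.
5. Chromone ⇒ chromanone (one-pot acylation and cyclisation of 4-bromoguaiacol with 3-chloropropanoic acid) ⇒ guaiacol ⇒ catechol. Guaiacol is used twice (rings B and C).

For the acid catalyst of step 5, the enantiomer that gives the 2R product is identified in the first run, and the route is written for it.

## Route

Step 1
Reactants: 1 catechol
Product: 2 guaiacol (2-methoxyphenol)
Conditions: MeI (1.0 equiv), K2CO3, acetone, 56 °C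
Reagents that add atoms: iodomethane, CI
Why: Williamson ether synthesis; with one equivalent of MeI the catechol monoanion is methylated once, and veratrole and unreacted catechol are removed by base extraction and distillation.

Step 2
Reactants: 2 guaiacol
Product: 3 4-bromo-2-methoxyphenol
Conditions: NBS, MeCN, 0 °C
Reagents that add atoms: N-bromosuccinimide, O=C1CCC(=O)N1Br
Why: Electrophilic aromatic bromination; OH is the stronger director and its para position is the least hindered, so the 4-bromide is formed.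

Step 3
Reactants: 3 4-bromo-2-methoxyphenol; 4 3-chloropropanoic acid
Product: 6 6-bromo-8-methoxychroman-4-one, via chloroethyl ketone 5 (not isolated)
Conditions: CF3SO3H, 80 °C; then 2 M NaOH aq, 0 °C to rt
Reagents that add atoms: none
Why: Friedel–Crafts (Fries-type) acylation ortho to the phenol OH, the para position being blocked by Br, followed by base-induced intramolecular Williamson cyclisation of the 2-hydroxyaryl 2-chloroethyl ketone, closes the pyranone ring.

Step 4
Reactants: 6 6-bromo-8-methoxychroman-4-one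
Product: 7 6-bromo-8-methoxy-4H-chromen-4-one
Conditions: IBX (2 equiv), DMSO, 85 °C
Reagents that add atoms: none
Why: IBX dehydrogenation of a ketone to the enone through its enol (Nicolaou oxidation); the aryl bromide and methyl ether are inert.

Step 5
Reactants: 7 6-bromo-8-methoxy-4H-chromen-4-one; 2 guaiacol (3 equiv)
Product: 9 4-[(2R)-6-bromo-8-methoxy-4-oxo-3,4-dihydro-2H-chromen-2-yl]-2-methoxyphenyl 2,2-dimethylpropanoate, via free-phenol flavanone 8 (not isolated)
Conditions: imidodiphosphorimidate acid HN[P(=NSO2CF3)(O2Ar*)]2 (Ar*O2 = 3,3'-bis[3,5-bis(trifluoromethyl)phenyl]-1,1'-binaphthalene-2,2'-diolate; 5 mol %; the enantiomer that delivers (2R)-8), CHCl3, −30 °C; then PivCl, pyridine, 0 °C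
Reagents that add atoms: pivaloyl chloride, CC(C)(C)C(=O)Cl
Why: Proposed new method: the confined, strongly acidic chiral imidodiphosphorimidate protonates the chromone carbonyl to a 4-hydroxybenzopyrylium ion held as a contact ion pair with the chiral anion, which also hydrogen-bonds the phenol OH of 2 and so delivers its para carbon (most nucleophilic, least hindered) to one face of C2; rearomatisation returns the proton to the catalyst, the enol tautomerises to the (2R)-flavanone, and this is capped in the same flask as the pivalate before it can racemise by ring opening. No enantioselective Friedel–Crafts hydroarylation of an unactivated chromone by a simple phenol C–H bond is known; the closest known reaction types are chiral-anion-controlled additions of silyl ketene acetals to 4-silyloxybenzopyrylium ions, asymmetric conjugate addition of arylboronic acids to chromones, and chiral Brønsted acid-catalysed para-selective Friedel–Crafts alkylation of phenols.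

Step 6
Reactants: 9 4-[(2R)-6-bromo-8-methoxy-4-oxo-3,4-dihydro-2H-chromen-2-yl]-2-methoxyphenyl 2,2-dimethylpropanoate
Product: 10 methyl (2R,3R)-5-bromo-2-[4-(2,2-dimethylpropanoyloxy)-3-methoxyphenyl]-7-methoxy-2,3-dihydro-1-benzofuran-3-carboxylate (trans)
Conditions: PhI(OAc)2 (1.2 equiv), conc. H2SO4 (2 equiv), HC(OMe)3, 0 °C to rt
Reagents that add atoms: trimethyl orthoformate, COC(OC)OC (ester OCH3); water, O (carbonyl oxygen on work-up)
Why: Hypervalent-iodine oxidative rearrangement of a flavanone (ring contraction by 1,2-aryl shift): the methyl enol ether of 9 is attacked at C3 by the trivalent iodine reagent anti to the C2 aryl, methanol adds to C4, and ring-B carbon C4a migrates from C4 to C3 with inversion as PhI leaves, so the pyranone becomes the dihydrofuran, C2 is untouched and the ester at C3 ends up trans to the aryl; the electron-poor pivaloyloxyaryl group suppresses the competing 2-aryl shift and oxidation of ring C.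

Step 7
Reactants: 10 methyl (2R,3R)-5-bromo-2-[4-(2,2-dimethylpropanoyloxy)-3-methoxyphenyl]-7-methoxy-2,3-dihydro-1-benzofuran-3-carboxylate
Product: 11 4-[(2R,3S)-5-bromo-3-(hydroxymethyl)-7-methoxy-2,3-dihydro-1-benzofuran-2-yl]-2-methoxyphenol
Conditions: LiAlH4, THF, 0 °C; then H2O, 15% NaOH aq
Reagents that add atoms: none
Why: Hydride reduction of the ester to the primary alcohol with simultaneous reductive cleavage of the pivalate; reduction outpaces enolisation at 0 °C, so both stereocentres are kept (the C3 descriptor changes to S only through priority rules), and the aryl bromide is inert at this temperature.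

Step 8
Reactants: 12 resorcinol
Product: 13 1,3-bis[tri(propan-2-yl)silyloxy]benzene
Conditions: TIPSCl (2.2 equiv), imidazole, DMF, rt
Reagents that add atoms: chlorotri(propan-2-yl)silane, CC(C)[Si](Cl)(C(C)C)C(C)C
Why: Silyl ether protection of both phenols; the bulky groups also block every ring position except C5 for the next step.

Step 9
Reactants: 13 1,3-bis[tri(propan-2-yl)silyloxy]benzene; 14 bromoethene (1 M in THF)
Product: 16 1-ethenyl-3,5-bis[tri(propan-2-yl)silyloxy]benzene, via arylboronate 15 (not isolated)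
Conditions: [Ir(OMe)(cod)]2 (1.5 mol %), 4,4'-di-tert-butyl-2,2'-bipyridine, B2pin2, THF, 80 °C; then 14, PdCl2(dppf), K3PO4 aq, 60 °C
Reagents that add atoms: bis(pinacolato)diboron, CC1(C)OB(OC1(C)C)B1OC(C)(C)C(C)(C)O1 (its boryl group is in intermediate 15 only)
Why: Sterically controlled iridium-catalysed aromatic C–H borylation at the only C–H with no ortho substituent (C5), then Suzuki–Miyaura coupling of the crude boronate with vinyl bromide in the same flask.

Step 10
Reactants: 11 4-[(2R,3S)-5-bromo-3-(hydroxymethyl)-7-methoxy-2,3-dihydro-1-benzofuran-2-yl]-2-methoxyphenol; 16 1-ethenyl-3,5-bis[tri(propan-2-yl)silyloxy]benzene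
Product: 18 gnetofuran A, via bis-silyl stilbene 17 (not isolated)
Conditions: Pd2(dba)3 (2.5 mol %), [HP(t-Bu)3]BF4 (10 mol %), Cy2NMe, 1,4-dioxane, 90 °C; then Bu4NF, AcOH, THF, 0 °C
Reagents that add atoms: none
Why: Mizoroki–Heck reaction: oxidative addition of the electron-rich aryl bromide to zerovalent palladium bearing P(t-Bu)3, syn insertion of the styrene and syn β-hydride elimination give the E-stilbene, and acetic acid-buffered fluoride then removes both silyl groups without opening the dihydrofuran or touching the stereocentres.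

## Compound list

1 | catechol (benzene-1,2-diol) | Oc1ccccc1O | starting material
2 | guaiacol (2-methoxyphenol) | COc1ccccc1O | intermediate
3 | 4-bromo-2-methoxyphenol | COc1cc(Br)ccc1O | intermediate
4 | 3-chloropropanoic acid | OC(=O)CCCl | starting material
5 | 1-(5-bromo-2-hydroxy-3-methoxyphenyl)-3-chloropropan-1-one | COc1cc(Br)cc(C(=O)CCCl)c1O | intermediate (not isolated)
6 | 6-bromo-8-methoxychroman-4-one (6-bromo-8-methoxy-2,3-dihydro-4H-chromen-4-one) | COc1cc(Br)cc2C(=O)CCOc12 | intermediate
7 | 6-bromo-8-methoxy-4H-chromen-4-one | COc1cc(Br)cc2C(=O)C=COc12 | intermediate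
8 | (2R)-6-bromo-2-(4-hydroxy-3-methoxyphenyl)-8-methoxy-2,3-dihydro-4H-chromen-4-one | COc1cc([C@@H]2Oc3c(OC)cc(Br)cc3C(=O)C2)ccc1O | intermediate (not isolated)
9 | 4-[(2R)-6-bromo-8-methoxy-4-oxo-3,4-dihydro-2H-chromen-2-yl]-2-methoxyphenyl 2,2-dimethylpropanoate | COc1cc([C@@H]2Oc3c(OC)cc(Br)cc3C(=O)C2)ccc1OC(=O)C(C)(C)C | intermediate
10 | methyl (2R,3R)-5-bromo-2-[4-(2,2-dimethylpropanoyloxy)-3-methoxyphenyl]-7-methoxy-2,3-dihydro-1-benzofuran-3-carboxylate (2,3-trans) | COc1cc([C@@H]2Oc3c(OC)cc(Br)cc3[C@H]2C(=O)OC)ccc1OC(=O)C(C)(C)C | intermediate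
11 | 4-[(2R,3S)-5-bromo-3-(hydroxymethyl)-7-methoxy-2,3-dihydro-1-benzofuran-2-yl]-2-methoxyphenol (2,3-trans) | COc1cc([C@@H]2Oc3c(OC)cc(Br)cc3[C@H]2CO)ccc1O | intermediate
12 | resorcinol (benzene-1,3-diol) | Oc1cccc(O)c1 | starting material
13 | 1,3-bis[tri(propan-2-yl)silyloxy]benzene | CC(C)[Si](Oc1cccc(O[Si](C(C)C)(C(C)C)C(C)C)c1)(C(C)C)C(C)C | intermediate
14 | bromoethene (vinyl bromide) | C=CBr | starting material
15 | 2-{3,5-bis[tri(propan-2-yl)silyloxy]phenyl}-4,4,5,5-tetramethyl-1,3,2-dioxaborolane | CC(C)[Si](Oc1cc(B2OC(C)(C)C(C)(C)O2)cc(O[Si](C(C)C)(C(C)C)C(C)C)c1)(C(C)C)C(C)C | intermediate (not isolated)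
16 | 1-ethenyl-3,5-bis[tri(propan-2-yl)silyloxy]benzene | C=Cc1cc(O[Si](C(C)C)(C(C)C)C(C)C)cc(O[Si](C(C)C)(C(C)C)C(C)C)c1 | intermediate
17 | 4-[(2R,3S)-5-[(E)-2-{3,5-bis[tri(propan-2-yl)silyloxy]phenyl}ethenyl]-3-(hydroxymethyl)-7-methoxy-2,3-dihydro-1-benzofuran-2-yl]-2-methoxyphenol | COc1cc([C@@H]2Oc3c(OC)cc(/C=C/c4cc(O[Si](C(C)C)(C(C)C)C(C)C)cc(O[Si](C(C)C)(C(C)C)C(C)C)c4)cc3[C@H]2CO)ccc1O | intermediate (not isolated)
18 | gnetofuran A, 5-[(E)-2-[(2R,3S)-2-(4-hydroxy-3-methoxyphenyl)-3-(hydroxymethyl)-7-methoxy-2,3-dihydro-1-benzofuran-5-yl]ethenyl]benzene-1,3-diol | COc1cc([C@@H]2Oc3c(OC)cc(/C=C/c4cc(O)cc(O)c4)cc3[C@H]2CO)ccc1O | target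

## Step count and risks

Total steps: 10. Longest linear sequence: 8 (steps 1 to 7, then step 10).

**Step 5 (the proposed new reaction).** Reactivity of guaiacol towards the protonated chromone, para versus ortho attack, and the level of enantiocontrol are all untested. The fallback uses the known asymmetric conjugate addition of an arylboronic acid to a chromone. It sets out from 3: acylation with PivCl and pyridine gives 4-bromo-2-methoxyphenyl 2,2-dimethylpropanoate F1. Palladium-catalysed borylation (Pd(OAc)2, XPhos, B2(OH)4, KOAc, EtOH, 80 °C) gives [4-(2,2-dimethylpropanoyloxy)-3-methoxyphenyl]boronic acid F2. F2 is added to chromone 7 with Pd(OCOCF3)2 and the t-BuPyOx enantiomer that gives 2R (NH4PF6, H2O, ClCH2CH2Cl, 60 °C); the cycle stays at divalent palladium, so the aryl bromide is untouched. The fallback comes back to the route at 9.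

**Step 6 (ring contraction).** Flavone formation, 3-methoxylation or some cis ester may erode the yield. The fallback moves the contraction from the enol ether to the alkene of a flav-3-ene, a known thallium-mediated ring contraction of 2H-chromenes. It sets out from 9: NaBH4 (MeOH/THF, 0 °C) gives 4-[(2R,4R)-6-bromo-4-hydroxy-8-methoxy-3,4-dihydro-2H-chromen-2-yl]-2-methoxyphenyl 2,2-dimethylpropanoate F3. Dehydration (cat. TsOH, toluene, 80 °C) gives 4-[(2R)-6-bromo-8-methoxy-2H-chromen-2-yl]-2-methoxyphenyl 2,2-dimethylpropanoate F4. Tl(NO3)3·3H2O (trivalent thallium) in MeOH/HC(OMe)3 at −20 °C effects the same anti-addition and 1,2-aryl shift to give 4-[(2R,3R)-5-bromo-3-(dimethoxymethyl)-7-methoxy-2,3-dihydro-1-benzofuran-2-yl]-2-methoxyphenyl 2,2-dimethylpropanoate F5. Aqueous HCl in THF gives 4-[(2R,3R)-5-bromo-3-formyl-7-methoxy-2,3-dihydro-1-benzofuran-2-yl]-2-methoxyphenyl 2,2-dimethylpropanoate F6. LiAlH4 (THF, 0 °C) reduces the aldehyde and removes the pivalate, and the fallback comes back to the route at 11.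

**Step 10 (Heck coupling and desilylation).** Oxidative addition of the electron-rich bromide may be slow, and some 1,1-diarylethene may form. The fallback forms the aryl–vinyl bond by Suzuki–Miyaura coupling on a preformed E-alkenylboronate. It sets out from 16: cross-metathesis with vinylboronic acid pinacol ester (second-generation Grubbs catalyst RuCl2(=CHPh)(PCy3)(H2IMes), CH2Cl2, 40 °C) gives 2-[(E)-2-{3,5-bis[tri(propan-2-yl)silyloxy]phenyl}ethenyl]-4,4,5,5-tetramethyl-1,3,2-dioxaborolane F7. F7 is coupled with bromide 11 (PdCl2(dppf), K3PO4 aq, 1,4-dioxane, 80 °C), and the fallback comes back to the route at 17, which is desilylated as in step 10 to 18.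

## Further compounds

F1 | step 5 | 4-bromo-2-methoxyphenyl 2,2-dimethylpropanoate | COc1cc(Br)ccc1OC(=O)C(C)(C)C
F2 | step 5 | [4-(2,2-dimethylpropanoyloxy)-3-methoxyphenyl]boronic acid | COc1cc(B(O)O)ccc1OC(=O)C(C)(C)C
F3 | step 6 | 4-[(2R,4R)-6-bromo-4-hydroxy-8-methoxy-3,4-dihydro-2H-chromen-2-yl]-2-methoxyphenyl 2,2-dimethylpropanoate | COc1cc([C@@H]2Oc3c(OC)cc(Br)cc3[C@H](O)C2)ccc1OC(=O)C(C)(C)C
F4 | step 6 | 4-[(2R)-6-bromo-8-methoxy-2H-chromen-2-yl]-2-methoxyphenyl 2,2-dimethylpropanoate | COc1cc([C@@H]2Oc3c(OC)cc(Br)cc3C=C2)ccc1OC(=O)C(C)(C)C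
F5 | step 6 | 4-[(2R,3R)-5-bromo-3-(dimethoxymethyl)-7-methoxy-2,3-dihydro-1-benzofuran-2-yl]-2-methoxyphenyl 2,2-dimethylpropanoate | COc1cc([C@@H]2Oc3c(OC)cc(Br)cc3[C@H]2C(OC)OC)ccc1OC(=O)C(C)(C)C
F6 | step 6 | 4-[(2R,3R)-5-bromo-3-formyl-7-methoxy-2,3-dihydro-1-benzofuran-2-yl]-2-methoxyphenyl 2,2-dimethylpropanoate | COc1cc([C@@H]2Oc3c(OC)cc(Br)cc3[C@H]2C=O)ccc1OC(=O)C(C)(C)C
F7 | step 10 | 2-[(E)-2-{3,5-bis[tri(propan-2-yl)silyloxy]phenyl}ethenyl]-4,4,5,5-tetramethyl-1,3,2-dioxaborolane | CC(C)[Si](Oc1cc(/C=C/B2OC(C)(C)C(C)(C)O2)cc(O[Si](C(C)C)(C(C)C)C(C)C)c1)(C(C)C)C(C)C
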